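I doubted your hunch. You took the rate to follow the precatalyst charge, which gave a factor of 10.9 for 120 µM against the 11 µM of the flask, and that was my first answer too.

| flask | substrate | coupling partner | precatalyst | remark |
|---|---|---|---|---|
| ochre | 11 mM | 19.8 mM | 7.4 µM | run made earlier |
| green | 11 mM | 19.8 mM | 16 µM | run made earlier |
| violet | 11 mM | 30 mM | 11 µM | run made earlier |
| flask | 11 mM | 19.8 mM | 11 µM |  |

| run | time / s | target / % | substrate / % |
|---|---|---|---|
| ochre | 30.0 | 12.0 | 87.8 |
| ochre | 60.0 | 22.0 | 78.5 |
| ochre | 90.0 | 27.1 | 71.2 |
| ochre | 120 | 31.6 | 68.3 |
| green | 10.0 | 6.3 | 93.7 |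
| green | 20.0 | 15.0 | 84.3 |
| green | 50.0 | 34.9 | 63.9 |
| green | 120 | 51.6 | 48.0 |
| violet | 15.0 | 10.7 | 88.8 |
| violet | 40.0 | 29.8 | 70.9 |
| violet | 80.0 | 43.6 | 55.6 |
| violet | 120 | 50.1 | 48.9 |

(each reading ± 0.5 percentage points)

* factor on the rate of making target when 10% of the substrate are converted if coupling partner is charged twice over
* factor on the rate when 10% of the substrate are converted if precatalyst is charged at 120 µM instead

- reactions considered so far: coupling partner + free catalyst <-> catalyst intermediate A; substrate + catalyst intermediate A -> catalyst intermediate B; catalyst intermediate B <-> catalyst intermediate C; catalyst intermediate C -> released group + catalyst intermediate D; catalyst intermediate D -> free catalyst + target; 2 coupling partner -> self-condensation product; coupling partner + precatalyst -> free catalyst + spent reagent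

Then I put that answer back in. With 120 µM it moved the mark of 10% conversion to about 2.12 s, earlier than the first green reading, and the early green readings pointed to an induction period: target stood at 6.3% after 10.0 s and at 15.0% after 20.0 s. So I read the early curve as target growing with t^n, and took the time exponent, the power of time in that early curve, as 1.25.

At a fixed conversion the rate is then n times the converted amount over the time, so rates at the mark go inversely as times to the mark; and if target at a fixed time follows c(precatalyst) linearly, with c(coupling partner) held, the rate at the mark rises as the n-th root of c(precatalyst). That gave me 6.75. Scaled from green, I put the mark of the flask at 19.5 s. With the same n, I put the mark of the violet run at 14.2 s, and the power of c(coupling partner) that joins these two estimated times gave 1.70 for the doubled charge.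

The forecast stood at 1.7 and 10, saying of its two corrections to the precatalyst factor “These roughly cancel, giving about 10”, so my ratio differed from it.

The flask gave 1.70 and 6.19.

    coupling partner + free catalyst ⇌ catalyst intermediate A (K = 37.0 M⁻¹, k = 3120 M⁻¹ s⁻¹)
    substrate + catalyst intermediate A → catalyst intermediate B (k = 20000 M⁻¹ s⁻¹)
    catalyst intermediate B ⇌ catalyst intermediate C (K = 12.8, k = 458 s⁻¹)
    catalyst intermediate C → released group + catalyst intermediate D (k = 185 s⁻¹)
    catalyst intermediate D → free catalyst + target (k = 214 s⁻¹)
    2 coupling partner → self-condensation product (k = 1.70 M⁻¹ s⁻¹)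
    coupling partner + precatalyst → free catalyst + spent reagent (k = 2.86 M⁻¹ s⁻¹)

At 0.200 min, ahead of the mark at 0.318 min, 61.1% of the catalyst in the flask was precatalyst. With 120 µM, the rate at the mark was 26.9 mM min⁻¹, and n places that mark at 3.08 s. In the flask, n times the converted 1.10 mM over 0.318 min comes to 4.33 mM min⁻¹, and the rate of making target at that moment was 4.34 mM min⁻¹.

Readings and results were computed with constants of no real substance; noise was put on by code.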